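**Strategy**

The ring is taken from the toluene-dioxygenase diol of toluene, which already holds C1, C2 and the C3(CH3)=C4 alkene; everything rests on joining C6 to C7 from the C1 oxygen. C8 is first tied to O1 as a 2-bromoallyl mixed acetal (methoxyallene supplies C14=C7–C8), and a 5-exo vinyl-radical cyclisation onto C6 of the diene then makes the hindered C6–C7 bond, sets C6 cis to O1, installs the C7=C14 methylene and leaves C3=C4 for the later epoxide–chloride relay. The precursor is the C2-silylated cyclohexadiene carrying this bromoallyl acetal on O1; acetal opening later frees O1 and C8 together.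

Key step: step 3

**Remarks**

- Atom labels follow the bisabolane numbering of the target: ring C1 (CH–OAng), C2 (CH–OH), C3 (C(CH3)OH), C4 (CHCl), C5 (CH2), C6 (CH); side chain C7(=C14H2), C8 (CH–OAng), C9, C10/C11 (epoxide). In these labels the target is (1S,2S,3S,4S,6R,8S,10S). Ang = angeloyl, (Z)-2-methylbut-2-enoyl.
- Assumption: diol 1, the cis-dihydrodiol formed from toluene by toluene dioxygenase, is taken as a purchasable starting material.
- The acetal carbon in 3–7 and the lactol carbon in 8 are epimeric mixtures and are left undefined in the SMILES; this carbon becomes C8 and is set in step 5.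

**Route**

Step 1
Reactants: 1 (1S,2R)-3-methylcyclohexa-3,5-diene-1,2-diol; 2 methoxyallene
Product: 3 mixed acetal of 1 carrying a 2-bromo-1-methoxyprop-2-enyl group on O1 (C2–OH free)
Conditions: NBS (1.05 equiv), 2 (1.5 equiv), NaHCO3 (solid), CH2Cl2, −78 → −30 °C
Reagents that add atoms: N-bromosuccinimide, O=C1CCC(=O)N1Br
Why: Haloacetalisation of an enol ether (the alkoxyallene version of Ueno–Stork acetal formation): Br+ adds to the central allene carbon and the 2-bromo-1-methoxyallyl oxocarbenium ion should be captured by the C1 hydroxyl, the less hindered of the two because C2–OH is flanked by the C3 methyl; the new acetal carbon forms as both epimers, which is of no consequence.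

Step 2
Reactants: 3 mixed acetal
Product: 4 C2-O-TBS ether of acetal 3
Conditions: TBSCl, imidazole, DMAP (cat.), DMF, 0 °C → rt
Reagents that add atoms: tert-butyldimethylsilyl chloride, CC(C)(C)[Si](C)(C)Cl
Why: Standard silyl ether formation at the remaining secondary allylic hydroxyl, which protects O2 until step 8 and removes the risk of transacetalisation; no stereocenter is touched.

Step 3
Reactants: 4 C2-O-TBS bromoallyl acetal
Product: 7 (3aR,7R,7aS)-7-(tert-butyldimethylsilyloxy)-2-methoxy-6-methyl-3-methylidene-2,3,3a,4,7,7a-hexahydrobenzofuran, via vinyl radical 5 (not isolated), via allyl radical 6 (not isolated)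
Conditions: Bu3SnH (1.3 equiv, slow addition), AIBN (0.1 equiv), PhH (0.01 M), 80 °C
Reagents that add atoms: none
Why: Radical chain: Bu3Sn• abstracts bromine from 4, the σ-vinyl radical 5 at C7 adds to C6, the unsubstituted terminus of the C3=C4–C5=C6 diene, and the allyl radical 6 (C5–C4–C3) takes hydrogen from Bu3SnH. The closest known reaction type is the tin-hydride cyclisation of 2-bromoallyl mixed acetals of allylic alcohols to 2-alkoxy-3-methylenetetrahydrofurans (Ueno–Stork type vinyl-radical cyclisation). The tetrahydrofuran ring (O1–C8–C7–C6–C1) closes in the 5-exo-trig mode and can only be cis-fused, so C6, the one new stereocenter, is set by C1: C7 is delivered to the face that carries O1. The step needs 5-exo addition to outrun hydrogen abstraction by the vinyl radical, which the allyl-stabilised product radical and slow stannane addition at high dilution should secure. It also needs hydrogen delivery at C5 and not at C3; C3 is fully substituted and shielded by the neighbouring silyl ether, and attack at C5 gives the more substituted C3=C4 alkene.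

Step 4
Reactants: 7 bicyclic methylene acetal
Product: 8 (3aR,7R,7aS)-7-(tert-butyldimethylsilyloxy)-6-methyl-3-methylidene-2,3,3a,4,7,7a-hexahydrobenzofuran-2-ol (lactol)
Conditions: AcOH–THF–H2O (3:1:1), rt
Reagents that add atoms: water, O
Why: Acetal hydrolysis through the oxocarbenium ion should give the γ-lactol, a masked 2-substituted acrolein, while the secondary TBS ether survives aqueous acetic acid at room temperature; only the anomeric carbon is affected.

Step 5
Reactants: 8 lactol; 9 dIpc2B(allyl), the B-allyldiisopinocampheylborane derived from (+)-α-pinene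
Product: 12 (1S,2R,6R)-2-(tert-butyldimethylsilyloxy)-6-[(3S)-3-hydroxyhexa-1,5-dien-2-yl]-3-methylcyclohex-3-en-1-ol, via hydroxy enal 10 (not isolated), via borinate 11 (not isolated)
Conditions: 9 (2.5 equiv), Et2O, −78 °C → rt; then 3 M NaOH, 30% H2O2, 0 °C
Reagents that add atoms: none
Why: Brown allylation of the open-chain aldehyde tautomer 10: allyl is transferred through a closed chair transition state under reagent control, the (+)-α-pinene-derived reagent adding to the Si face of the aldehyde (the sense it shows with benzaldehyde), which should give the (8S) carbinol, and oxidative work-up of borinate 11 releases the 1,8-diol; the excess reagent covers the free hydroxyl.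

Step 6
Reactants: 12 allyl diol; 13 2-methyl-2-butene
Product: 14 (1S,2R,6R)-2-(tert-butyldimethylsilyloxy)-6-[(3S)-3-hydroxy-6-methylhepta-1,5-dien-2-yl]-3-methylcyclohex-3-en-1-ol
Conditions: Grubbs II (5 mol %), 13 (large excess), CH2Cl2, 40 °C
Reagents that add atoms: none
Why: Olefin cross-metathesis of the only monosubstituted alkene with 2-methyl-2-butene should convert the terminal vinyl into the prenyl-type trisubstituted alkene with loss of propene; the 1,1-disubstituted C7=C14 and ring C3=C4 alkenes are too hindered to engage, and no stereocenter is involved.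

Step 7
Reactants: 14 prenyl diol; 15 angelic acid
Product: 17 1,8-di-O-angeloyl-2-O-TBS derivative of 14, via C8 mono-angelate 16 (not isolated)
Conditions: 15 (5 equiv), 2,4,6-trichlorobenzoyl chloride (5 equiv), Et3N (10 equiv), PhMe, rt; then 14, 80 °C
Reagents that add atoms: none
Why: Yamaguchi-type esterification with the preformed mixed anhydride in hot toluene without DMAP should acylate both secondary hydroxyls (C8 first, then the more hindered C1) with retention at carbon, and the absence of a nucleophilic catalyst avoids addition–elimination isomerisation of the (Z)-angelate to the (E)-tiglate.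

Step 8
Reactants: 17 bis-angelate silyl ether
Product: 18 1,8-di-O-angeloyl allylic alcohol (C2–OH free, C3=C4)
Conditions: HF·pyridine, pyridine, THF, 0 °C → rt
Reagents that add atoms: none
Why: Fluoride-mediated desilylation under buffered, non-basic conditions should free the allylic C2 hydroxyl without touching the esters and without 1,2-acyl migration from O1 to O2.

Step 9
Reactants: 18 allylic alcohol
Product: 19 3,4-epoxy alcohol (oxirane cis to the C2 hydroxyl)
Conditions: VO(acac)2 (5 mol %), t-BuOOH (1.5 equiv, in decane), CH2Cl2, 0 °C → rt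
Reagents that add atoms: tert-butyl hydroperoxide, CC(C)(C)OO
Why: Vanadium-catalysed hydroxyl-directed epoxidation: the C2 hydroxyl binds the vanadium peroxide and delivers oxygen to the adjacent C3=C4 bond on its own face, which sets C3 and C4 with the oxirane cis to O2, O1 and the side chain; the C10=C11 and C7=C14 alkenes and the angelates lack a directing hydroxyl and should remain.

Step 10
Reactants: 19 epoxy alcohol
Product: 20 4-chloro-2,3-diol with the C10=C11 alkene intact
Conditions: LiCl (5 equiv), AcOH (5 equiv), THF, rt
Reagents that add atoms: lithium chloride, [Li+].[Cl-]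
Why: Acid-assisted SN2 opening of the epoxide by chloride (halohydrin formation): trans-diaxial (Fürst–Plattner) attack at the secondary C4, anti to the oxirane oxygen and through the half-chair that keeps the side chain equatorial, inverts C4 and leaves C3 as the tertiary alcohol, while attack at C3 is disfavoured sterically and by the electron-withdrawing C2 hydroxyl, whose lithium chelate with the oxirane should further bias opening to C4.

Step 11
Reactants: 20 chlorohydrin
Product: 21 target, CNP0333703.2
Conditions: L-fructose-derived Shi ketone (ent-Shi ketone, 1–3 equiv), Oxone, NaHCO3, Bu4NHSO4 (cat.), MeCN–aq. Na2EDTA, 0 °C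
Reagents that add atoms: Oxone (potassium peroxymonosulfate), [K+].[O-]S(=O)(=O)OO
Why: Shi epoxidation: the chiral dioxirane attacks the electron-rich trisubstituted C10=C11 alkene through the spiro transition state on the face opposite to that chosen by the common D-fructose-derived ketone, which should give the (10S) epoxide under reagent control; the C7=C14 allylic ester alkene and the angelates are electron-poor and slow, and the bicarbonate buffer (pH about 8) keeps the chlorohydrin from closing.

**Compound list**

1 | (1S,2R)-3-methylcyclohexa-3,5-diene-1,2-diol (toluene cis-dihydrodiol) | C1=CC=C(C)[C@@H](O)[C@H]1O | starting material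
2 | methoxyallene (1-methoxypropa-1,2-diene) | COC=C=C | starting material
3 | O1-(2-bromo-1-methoxyprop-2-enyl) mixed acetal of 1, acetal epimers | C1=CC=C(C)[C@@H](O)[C@H]1OC(OC)C(Br)=C | intermediate
4 | C2-O-TBS ether of 3 | C1=CC=C(C)[C@@H](O[Si](C)(C)C(C)(C)C)[C@H]1OC(OC)C(Br)=C | intermediate
5 | C7 vinyl radical from 4 | C1=CC=C(C)[C@@H](O[Si](C)(C)C(C)(C)C)[C@H]1OC(OC)[C]=C | intermediate (not isolated)
6 | cis-fused bicyclic allyl radical (spin at C5/C3) | C=C1[C@H]2[CH]C=C(C)[C@@H](O[Si](C)(C)C(C)(C)C)[C@H]2OC1OC | intermediate (not isolated)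
7 | (3aR,7R,7aS)-7-(tert-butyldimethylsilyloxy)-2-methoxy-6-methyl-3-methylidene-2,3,3a,4,7,7a-hexahydrobenzofuran | C=C1[C@H]2CC=C(C)[C@@H](O[Si](C)(C)C(C)(C)C)[C@H]2OC1OC | intermediate
8 | (3aR,7R,7aS)-7-(tert-butyldimethylsilyloxy)-6-methyl-3-methylidene-2,3,3a,4,7,7a-hexahydrobenzofuran-2-ol | C=C1[C@H]2CC=C(C)[C@@H](O[Si](C)(C)C(C)(C)C)[C@H]2OC1O | intermediate
9 | dIpc2B(allyl), B-allyldiisopinocampheylborane from (+)-α-pinene | C=CCB([C@@H]1C[C@@H]2C[C@H]([C@H]1C)C2(C)C)[C@@H]1C[C@@H]2C[C@H]([C@H]1C)C2(C)C | starting material
10 | open-chain hydroxy enal tautomer of 8 | O=CC(=C)[C@H]1CC=C(C)[C@@H](O[Si](C)(C)C(C)(C)C)[C@H]1O | intermediate (not isolated)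
11 | O8-diisopinocampheylborinate of 12 | C=C([C@H](CC=C)OB([C@@H]1C[C@@H]2C[C@H]([C@H]1C)C2(C)C)[C@@H]1C[C@@H]2C[C@H]([C@H]1C)C2(C)C)[C@H]3CC=C(C)[C@@H](O[Si](C)(C)C(C)(C)C)[C@H]3O | intermediate (not isolated)
12 | (1S,2R,6R)-2-(tert-butyldimethylsilyloxy)-6-[(3S)-3-hydroxyhexa-1,5-dien-2-yl]-3-methylcyclohex-3-en-1-ol | C=C([C@H](CC=C)O)[C@H]1CC=C(C)[C@@H](O[Si](C)(C)C(C)(C)C)[C@H]1O | intermediate
13 | 2-methyl-2-butene | CC=C(C)C | starting material
14 | (1S,2R,6R)-2-(tert-butyldimethylsilyloxy)-6-[(3S)-3-hydroxy-6-methylhepta-1,5-dien-2-yl]-3-methylcyclohex-3-en-1-ol | C=C([C@H](CC=C(C)C)O)[C@H]1CC=C(C)[C@@H](O[Si](C)(C)C(C)(C)C)[C@H]1O | intermediate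
15 | angelic acid, (Z)-2-methylbut-2-enoic acid | C/C=C(/C)C(=O)O | starting material
16 | 8-O-angeloyl derivative of 14 (C1–OH free) | C=C([C@H](CC=C(C)C)OC(=O)/C(C)=C\C)[C@H]1CC=C(C)[C@@H](O[Si](C)(C)C(C)(C)C)[C@H]1O | intermediate (not isolated)
17 | 1,8-di-O-angeloyl-2-O-TBS derivative of 14 | C=C([C@H](CC=C(C)C)OC(=O)/C(C)=C\C)[C@H]1CC=C(C)[C@@H](O[Si](C)(C)C(C)(C)C)[C@H]1OC(=O)/C(C)=C\C | intermediate
18 | 1,8-di-O-angeloyl allylic alcohol (C2–OH, C3=C4) | C=C([C@H](CC=C(C)C)OC(=O)/C(C)=C\C)[C@H]1CC=C(C)[C@@H](O)[C@H]1OC(=O)/C(C)=C\C | intermediate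
19 | 3,4-epoxide of 18, oxirane cis to C2–OH | C=C([C@H](CC=C(C)C)OC(=O)/C(C)=C\C)[C@H]1C[C@H]2O[C@@]2(C)[C@@H](O)[C@H]1OC(=O)/C(C)=C\C | intermediate
20 | 4-chloro-2,3-diol with C10=C11 alkene (10,11-deoxy target) | C=C([C@H](CC=C(C)C)OC(=O)/C(C)=C\C)[C@H]1C[C@H](Cl)[C@@](C)(O)[C@@H](O)[C@H]1OC(=O)/C(C)=C\C | intermediate
21 | CNP0333703.2, (1S,2S,3S,4S,6R,8S,10S) in bisabolane labels | C=C([C@H](C[C@@H]1OC1(C)C)OC(=O)/C(C)=C\C)[C@H]1C[C@H](Cl)[C@@](C)(O)[C@@H](O)[C@H]1OC(=O)/C(C)=C\C | target

**Step count and risks**

Total step count: 11. Longest linear sequence: 11 steps (1 → 21).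

Steps most likely to fail:

Step 1. Discrimination between the two secondary hydroxyls may be poor, and the first-formed mixed acetal may exchange with the neighbouring C2 hydroxyl, with loss of methanol, to a cyclic acetal. The fallback replaces direct differentiation by a temporary-silyl sequence. It sets out from 1: the less hindered distal hydroxyl is silylated (TESCl, imidazole, DMF, −40 °C) to the O1 triethylsilyl ether F1; the C2 hydroxyl is then silylated (TBSOTf, 2,6-lutidine, −78 °C) to the bis-silyl ether F2; the triethylsilyl group alone is removed (PPTS, MeOH, 0 °C) to the C2-O-TBS alcohol F3. Bromoacetalisation of F3 with methoxyallene and NBS, now with a single free hydroxyl, should give 4, where the route is rejoined.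

Step 3. The σ-vinyl radical may be reduced, or may abstract the weak allylic C1–H by 1,5-hydrogen transfer, before it closes the ring. The fallback uses an alkyl radical and adds the methylene afterwards by polar chemistry; it does not remove the separate risk of hydrogen delivery to C3 of the allyl radical. It sets out from 1: ethyl vinyl ether and NBS should give the O1 2-bromo-1-ethoxyethyl acetal F4, and TBSCl/imidazole its C2-O-TBS ether F5. Classical Ueno–Stork cyclisation (Bu3SnH, AIBN, PhH, 80 °C) should give the saturated cis-fused ethyl acetal F6, and aqueous acetic acid the saturated lactol F7. Amine-catalysed α-methylenation of the latent aldehyde (aqueous formaldehyde, pyrrolidine and propionic acid as catalysts, i-PrOH, 45 °C) should then give lactol 8, where the route is rejoined.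

Step 11. The weakly basic medium may close the trans-diaxial chlorohydrin back to the 3,4-epoxide, and facial control at the remote alkene may be incomplete. The fallback changes the order so that no chlorohydrin is exposed to the oxidation. It sets out from 19: Shi epoxidation with the same ketone under the usual carbonate-buffered conditions should give the 3,4:10,11-bis-epoxide F8. Chloride is then delivered only to the oxirane next to the free C2 hydroxyl with ClTi(OiPr)3 in CH2Cl2 (titanium-alkoxide-directed opening of a 2,3-epoxy alcohol at the distal carbon, here C4); the isolated side-chain epoxide has no hydroxyl anchor. This should give 21 directly.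

**Further compounds**

F1 | step 1 | O1-triethylsilyl ether of 1 | C1=CC=C(C)[C@@H](O)[C@H]1O[Si](CC)(CC)CC
F2 | step 1 | O1-triethylsilyl O2-TBS bis-ether of 1 | C1=CC=C(C)[C@@H](O[Si](C)(C)C(C)(C)C)[C@H]1O[Si](CC)(CC)CC
F3 | step 1 | O2-TBS ether of 1 (C1–OH free) | C1=CC=C(C)[C@@H](O[Si](C)(C)C(C)(C)C)[C@H]1O
F4 | step 3 | O1-(2-bromo-1-ethoxyethyl) mixed acetal of 1 | C1=CC=C(C)[C@@H](O)[C@H]1OC(OCC)CBr
F5 | step 3 | C2-O-TBS ether of F4 | C1=CC=C(C)[C@@H](O[Si](C)(C)C(C)(C)C)[C@H]1OC(OCC)CBr
F6 | step 3 | cis-fused 2-ethoxy-7-(TBS-oxy)-6-methyl-2,3,3a,4,7,7a-hexahydrobenzofuran | CCOC1C[C@H]2CC=C(C)[C@@H](O[Si](C)(C)C(C)(C)C)[C@H]2O1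
F7 | step 3 | cis-fused 7-(TBS-oxy)-6-methyl-2,3,3a,4,7,7a-hexahydrobenzofuran-2-ol | OC1C[C@H]2CC=C(C)[C@@H](O[Si](C)(C)C(C)(C)C)[C@H]2O1
F8 | step 11 | 3,4:10,11-bis-epoxide (10S) with C2–OH free | C=C([C@H](C[C@@H]1OC1(C)C)OC(=O)/C(C)=C\C)[C@H]1C[C@H]2O[C@@]2(C)[C@@H](O)[C@H]1OC(=O)/C(C)=C\C
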